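Ring numbering: C1 = tertiary carbinol carrying C7H2OBz, C2 = CH(OBz), C3 = CH(OH), C4=C5, C6 = CHCl. The enabling feature is that the oxygens on the adjacent ring carbons C1 and C2 lie on the same face of the six-membered ring. They form a cis-1,2-diol of one tertiary and one secondary carbinol, which is what a metal-bridged ketone/aldehyde pinacol coupling delivers.
Retrosynthetic cuts, in order: C6–Cl (back to the C1–C6 vinyl epoxide, and from there to a trans-1,6-diol); the C4=C5 π bond (back to a cis-4,5-diol kept as its acetonide); the ring bond C1–C2 (back to an open-chain 1,6-keto-aldehyde); C1–C7 (back to a galactonic Weinreb amide and an alkoxymethyllithium).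
Forward: a galactopyranoside is protected, opened through its 1,5-lactone, extended by C7 and oxidised at the far end. The only ring of the target, the carbocycle, closes in the SmI2 step, and alkene, epoxide and chloride follow.
Stereochemistry: C6, C5, C4 and C3 are C2, C3, C4 and C5 of D-galactose. C1 and C2 arise in the pinacol step, cis to each other through the samarium bridge and anti to the cis-1,4 oxygens on C3 and C6. C6 is inverted twice (epoxide closure, chloride opening) and so keeps the galactose sense.
Key step: step 12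

Assumption: the D-galactose chiral pool is entered through commercial phenyl 1-thio-β-D-galactopyranoside, whose anomeric group can later be removed without strong acid; tributyl(iodomethyl)stannane, 4-methoxybenzyl alcohol, 4-methoxybenzyl chloride and benzoyl chloride are likewise bought.
Conventions: chain compounds keep galactose numbering G1–G6 (G1 = C1, G2 = C6, G3 = C5, G4 = C4, G5 = C3, G6 = C2). The carbocycle is viewed with C1 to C6 running clockwise, and "upper" points to the viewer. PMB = 4-methoxybenzyl, TBS = tert-butyldimethylsilyl, TIPS = triisopropylsilyl, Bz = benzoyl.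

Step 1
Reactants: 1 phenyl 1-thio-β-D-galactopyranoside
Product: 3 phenyl 3,4-O-isopropylidene-1-thio-β-D-galactopyranoside, via 6-O-methoxyisopropyl mixed acetal 2 (not isolated)
Conditions: Me2C(OMe)2 (solvent), CSA (cat.), rt; Et3N; then MeOH/H2O 10:1, 60 °C
Reagents that add atoms: 2,2-dimethoxypropane, COC(C)(C)OC
Why: Acid-catalysed transketalisation under thermodynamic control puts the dioxolane on the only cis-vicinal diol of the pyranoside (O3/O4), while O6 is caught as an acyclic mixed acetal that warm aqueous methanol cleaves without touching the ring ketal; no stereocentre changes.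

Step 2
Reactants: 3 phenyl 3,4-O-isopropylidene-1-thio-β-D-galactopyranoside
Product: 4 phenyl 6-O-TBS-3,4-O-isopropylidene-1-thio-β-D-galactopyranoside
Conditions: TBSCl, imidazole, DMF, 0 °C
Reagents that add atoms: tert-butyldimethylsilyl chloride, CC(C)(C)[Si](C)(C)Cl
Why: Silyl ether formation with a bulky chlorosilane picks the primary O6–H over the secondary O2–H on steric grounds.

Step 3
Reactants: 4 phenyl 6-O-TBS-3,4-O-isopropylidene-1-thio-β-D-galactopyranoside; 5 4-methoxybenzyl chloride
Product: 6 phenyl 6-O-TBS-3,4-O-isopropylidene-2-O-PMB-1-thio-β-D-galactopyranoside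
Conditions: NaH, Bu4NI (cat.), DMF, 0 °C to rt
Reagents that add atoms: 4-methoxybenzyl chloride (5), COc1ccc(CCl)cc1
Why: Williamson ether synthesis on the last free hydroxyl; PMB is chosen because this ether must later be removed next to a ring alkene, where hydrogenolysis of a plain benzyl ether would not be possible.

Step 4
Reactants: 6 phenyl 6-O-TBS-3,4-O-isopropylidene-2-O-PMB-1-thio-β-D-galactopyranoside
Product: 7 6-O-TBS-3,4-O-isopropylidene-2-O-PMB-D-galactopyranose (lactol; anomeric mixture)
Conditions: NBS, acetone/H2O 9:1, −15 °C; aq NaHCO3 quench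
Reagents that add atoms: water, O
Why: Thioglycoside hydrolysis (bromonium transfer to sulfur, loss of the sulfenyl bromide, capture of the oxocarbenium ion by water) frees the lactol without the strong acid an O-glycoside would need, so ketal, TBS and PMB groups stay, and the anomeric mixture is of no consequence because G1 becomes sp2 in the next step.

Step 5
Reactants: 7 6-O-TBS-3,4-O-isopropylidene-2-O-PMB-D-galactopyranose
Product: 8 6-O-TBS-3,4-O-isopropylidene-2-O-PMB-D-galactono-1,5-lactone
Conditions: Dess–Martin periodinane, CH2Cl2, rt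
Reagents that add atoms: none
Why: Dess–Martin oxidation of a lactol to the δ-lactone runs under neutral, non-epimerising conditions.

Step 6
Reactants: 8 6-O-TBS-3,4-O-isopropylidene-2-O-PMB-D-galactono-1,5-lactone
Product: 9 6-O-TBS-3,4-O-isopropylidene-N-methoxy-N-methyl-2-O-PMB-D-galactonamide (open chain; 5-OH free)
Conditions: MeNH(OMe)·HCl, AlMe3, CH2Cl2, 0 °C to rt; aq potassium sodium tartrate
Reagents that add atoms: N,O-dimethylhydroxylamine hydrochloride, CNOC.Cl
Why: Weinreb aminolysis of the lactone by the aluminium amide opens the pyranose ring and leaves O5–H as the only free hydroxyl, which is how O5 is told apart from O2 and O6.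

Step 7
Reactants: 9 6-O-TBS-3,4-O-isopropylidene-N-methoxy-N-methyl-2-O-PMB-D-galactonamide
Product: 10 6-O-TBS-3,4-O-isopropylidene-N-methoxy-N-methyl-2-O-PMB-5-O-TIPS-D-galactonamide
Conditions: TIPSOTf, 2,6-lutidine, CH2Cl2, 0 °C to rt (crude 9 used directly)
Reagents that add atoms: triisopropylsilyl trifluoromethanesulfonate, CC(C)[Si](C(C)C)(C(C)C)OS(=O)(=O)C(F)(F)F
Why: Silylation with a silyl triflate is fast enough to outrun relactonisation, and TIPS is chosen because it has to outlast removal of the primary TBS group, hot aqueous acetic acid and HCl.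

Step 8
Reactants: 11 tributyl(iodomethyl)stannane; 12 4-methoxybenzyl alcohol
Product: 13 tributyl{[(4-methoxybenzyl)oxy]methyl}stannane
Conditions: 12, NaH, THF/DMF, 0 °C; then 11, rt
Reagents that add atoms: tributyl(iodomethyl)stannane (11), CCCC[Sn](CCCC)(CCCC)CI
Why: Williamson-type SN2 displacement of the primary iodide by the alkoxide is the standard access to alkoxymethylstannanes.

Step 9
Reactants: 10 6-O-TBS-3,4-O-isopropylidene-N-methoxy-N-methyl-2-O-PMB-5-O-TIPS-D-galactonamide; 13 tributyl{[(4-methoxybenzyl)oxy]methyl}stannane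
Product: 15 open-chain ketone (G1 = C=O bearing C7H2OPMB; G2-OPMB; G3,G4-O-isopropylidene; G5-OTIPS; G6-OTBS; D-galacto), via 4-methoxybenzyloxymethyllithium 14 (not isolated)
Conditions: 13, n-BuLi, THF, −78 °C; then 10, −78 °C; AcOH quench at −78 °C
Reagents that add atoms: stannane 13 (delivers CH2OPMB), CCCC[Sn](CCCC)(CCCC)COCc1ccc(OC)cc1
Why: Tin–lithium exchange gives the α-alkoxymethyllithium, which adds only once to the amide (Weinreb ketone synthesis) because the chelated tetrahedral adduct holds until the cold acid quench, so G2 next to the new ketone is not epimerised.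

Step 10
Reactants: 15 open-chain ketone with G6-OTBS
Product: 16 open-chain hydroxy ketone (as 15 but G6-OH free)
Conditions: HF·pyridine, pyridine, THF, 0 °C
Reagents that add atoms: none
Why: In this selective desilylation, buffered HF removes the unhindered primary TBS ether far faster than the secondary TIPS ether, and ketal, PMB ethers and ketone are inert.

Step 11
Reactants: 16 open-chain hydroxy ketone
Product: 17 open-chain 1,6-keto-aldehyde (G1 = PMBOCH2 ketone; G2-OPMB; G3,G4-O-isopropylidene; G5-OTIPS; G6 = CHO)
Conditions: Dess–Martin periodinane, CH2Cl2, 0 °C to rt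
Reagents that add atoms: none
Why: Dess–Martin oxidation stops at the aldehyde and is free of base, so the α-silyloxy centre G5 does not epimerise and the keto-aldehyde does not undergo aldol reaction; the product is used at once.

Step 12
Reactants: 17 open-chain 1,6-keto-aldehyde
Product: 18 cyclitol cis-1,2-diol (1-OH and 2-OH lower face; C7H2OPMB upper; 3-OTIPS upper; 4,5-O-isopropylidene lower; 6-OPMB upper)
Conditions: SmI2 (0.1 M in THF, 3 equiv), t-BuOH (3 equiv), THF, −78 to −20 °C, dilute solution of 17 added to the reductant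
Reagents that add atoms: none
Why: Divalent samarium gives one electron to the aldehyde, the more easily reduced and less hindered carbonyl group, and the resulting ketyl, held to the ketone oxygen by the oxophilic trivalent samarium, adds through its carbon (C2) to the ketone carbon (C1); a second electron and t-BuOH turn the samarium diolate into the diol. This is the SmI2 pinacol cyclisation known for sugar-derived 1,6-dicarbonyl compounds on the way to inositols and carbasugars. The cyclohexane closes in the 6-exo-trig mode, helped by the cis-dioxolane, which already holds both chain ends on one side. The samarium bridge between the two oxygens makes the new C1–O and C2–O bonds cis. Dipole and steric repulsion sets each new C–O bond anti to the neighbouring one (C2–O against C3–OTIPS, C1–O against C6–OPMB), and because these two controllers are cis-1,4 they ask for the same lower face, which fixes both new stereocentres and leaves C7 on the upper face. The step needs ketyl formation at the aldehyde rather than reductive loss of an α-alkoxy group from the ketone, which is secured by ether instead of ester groups on C6 and C7, by low temperature, by the absence of HMPA and by t-BuOH as a mild proton source, while dilution suppresses intermolecular coupling.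

Step 13
Reactants: 18 cyclitol cis-1,2-diol; 19 benzoyl chloride
Product: 20 2-O-benzoate of 18 (1-OH free)
Conditions: BzCl, pyridine, DMAP (cat.), CH2Cl2, 0 °C to rt
Reagents that add atoms: benzoyl chloride (19), O=C(Cl)c1ccccc1
Why: DMAP-catalysed acylation esterifies only the secondary C2–OH, the tertiary C1–OH being too hindered.

Step 14
Reactants: 20 2-O-benzoate
Product: 21 1,4,5-triol (4-OH and 5-OH lower face and cis; 2-OBz; 3-OTIPS; 6-OPMB; C7-OPMB)
Conditions: AcOH/H2O 4:1, 60 °C
Reagents that add atoms: none
Why: Acid hydrolysis removes the cis-fused ketal, while PMB ethers, benzoate and the acid-resistant TIPS ether survive aqueous acetic acid.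

Step 15
Reactants: 21 1,4,5-triol
Product: 22 4,5-cyclic thionocarbonate
Conditions: 1,1'-thiocarbonyldiimidazole, toluene, 80 °C
Reagents that add atoms: 1,1'-thiocarbonyldiimidazole, S=C(n1ccnc1)n1ccnc1
Why: Cyclic thionocarbonate formation (first half of the Corey–Winter olefination) is possible only across the cis-4,5-diol, and the tertiary C1–OH is not acylated.

Step 16
Reactants: 22 4,5-cyclic thionocarbonate
Product: 23 cyclohexene (C4=C5; 1-OH lower; 2-OBz lower; 3-OTIPS upper; 6-OPMB upper; C7H2OPMB upper)
Conditions: P(OMe)3 (neat), 110 °C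
Reagents that add atoms: none
Why: In the Corey–Winter olefination the phosphite removes sulfur and the resulting dioxolanylidene loses CO2 in a stereospecific syn cycloreversion to the cis ring alkene, and since C3 and C6 carry plain ethers at this stage the nucleophilic phosphite finds no allylic leaving group.

Step 17
Reactants: 23 bis-PMB cyclohexene
Product: 24 1,6,7-triol (6-OH upper and allylic; 1-OH lower; C7H2OH upper; 2-OBz; 3-OTIPS)
Conditions: DDQ, CH2Cl2/aq NaH2PO4–Na2HPO4 buffer (pH 7) 10:1, 0 °C
Reagents that add atoms: none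
Why: In this oxidative PMB cleavage DDQ abstracts benzylic hydride from both electron-rich ethers and water hydrolyses the oxocarbenium ions, a deprotection that leaves alkene, benzoate and TIPS ether alone.

Step 18
Reactants: 24 1,6,7-triol; 19 benzoyl chloride
Product: 25 2,7-dibenzoate trans-1,6-diol
Conditions: BzCl (1 equiv), pyridine, CH2Cl2, −40 °C
Reagents that add atoms: benzoyl chloride (19), O=C(Cl)c1ccccc1
Why: Selective acylation at low temperature takes the primary C7–OH in preference to the secondary C6–OH next to the quaternary carbon and to the tertiary C1–OH.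

Step 19
Reactants: 25 2,7-dibenzoate trans-1,6-diol
Product: 26 C1–C6 vinyl epoxide (oxirane oxygen on the lower face; 2-OBz; 3-OTIPS; C7H2OBz)
Conditions: PPh3, DIAD, THF, 0 °C to rt
Reagents that add atoms: none
Why: In this Mitsunobu cyclodehydration of a trans-1,2-diol the secondary allylic C6–OH is activated as its oxyphosphonium ion and displaced from the lower face by the antiperiplanar C1 oxygen, which inverts C6 and places the epoxide on the lower face in a neutral medium that does not move the benzoates.

Step 20
Reactants: 26 C1–C6 vinyl epoxide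
Product: 27 3-O-TIPS chlorohydrin (6-Cl upper; 1-OH lower)
Conditions: HCl (1 M in Et2O), CH2Cl2, −40 to 0 °C
Reagents that add atoms: hydrogen chloride, Cl
Why: In this acid-promoted SN2 opening of a vinyl epoxide, chloride attacks the allylic C6 from the upper face, anti to the departing oxygen (Fürst–Plattner trans-diaxial opening), which inverts C6 a second time, whereas the fully substituted C1 flanked by two acyloxy-bearing carbons neither ionises nor admits backside attack.

Step 21
Reactants: 27 3-O-TIPS chlorohydrin
Product: 28 target, (1R,2R,3S,6R) in the numbering used here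
Conditions: HF·pyridine, THF, 0 °C to rt
Reagents that add atoms: none
Why: Fluoride-mediated desilylation in an acidic medium frees C3–OH without the benzoate migration or epoxide re-closure that a basic fluoride source could cause.

Compound list
1 | phenyl 1-thio-β-D-galactopyranoside | OC[C@H]1O[C@@H](Sc2ccccc2)[C@H](O)[C@@H](O)[C@H]1O | starting material
2 | phenyl 3,4-O-isopropylidene-6-O-(2-methoxypropan-2-yl)-1-thio-β-D-galactopyranoside (not isolated) | COC(C)(C)OC[C@H]1O[C@@H](Sc2ccccc2)[C@H](O)[C@H]3OC(C)(C)O[C@H]31 | intermediate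
3 | phenyl 3,4-O-isopropylidene-1-thio-β-D-galactopyranoside | OC[C@H]1O[C@@H](Sc2ccccc2)[C@H](O)[C@H]3OC(C)(C)O[C@H]31 | intermediate
4 | phenyl 6-O-TBS-3,4-O-isopropylidene-1-thio-β-D-galactopyranoside | CC(C)(C)[Si](C)(C)OC[C@H]1O[C@@H](Sc2ccccc2)[C@H](O)[C@H]3OC(C)(C)O[C@H]31 | intermediate
5 | 4-methoxybenzyl chloride | COc1ccc(CCl)cc1 | starting material
6 | phenyl 6-O-TBS-3,4-O-isopropylidene-2-O-PMB-1-thio-β-D-galactopyranoside | CC(C)(C)[Si](C)(C)OC[C@H]1O[C@@H](Sc2ccccc2)[C@H](OCc2ccc(OC)cc2)[C@H]3OC(C)(C)O[C@H]31 | intermediate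
7 | 6-O-TBS-3,4-O-isopropylidene-2-O-PMB-D-galactopyranose (anomeric mixture) | CC(C)(C)[Si](C)(C)OC[C@H]1OC(O)[C@H](OCc2ccc(OC)cc2)[C@H]3OC(C)(C)O[C@H]31 | intermediate
8 | 6-O-TBS-3,4-O-isopropylidene-2-O-PMB-D-galactono-1,5-lactone | CC(C)(C)[Si](C)(C)OC[C@H]1OC(=O)[C@H](OCc2ccc(OC)cc2)[C@H]3OC(C)(C)O[C@H]31 | intermediate
9 | 6-O-TBS-3,4-O-isopropylidene-N-methoxy-N-methyl-2-O-PMB-D-galactonamide | CON(C)C(=O)[C@H](OCc1ccc(OC)cc1)[C@H]2OC(C)(C)O[C@H]2[C@H](O)CO[Si](C)(C)C(C)(C)C | intermediate
10 | 6-O-TBS-3,4-O-isopropylidene-N-methoxy-N-methyl-2-O-PMB-5-O-TIPS-D-galactonamide | CON(C)C(=O)[C@H](OCc1ccc(OC)cc1)[C@H]2OC(C)(C)O[C@H]2[C@H](O[Si](C(C)C)(C(C)C)C(C)C)CO[Si](C)(C)C(C)(C)C | intermediate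
11 | tributyl(iodomethyl)stannane | CCCC[Sn](CCCC)(CCCC)CI | starting material
12 | 4-methoxybenzyl alcohol | COc1ccc(CO)cc1 | starting material
13 | tributyl{[(4-methoxybenzyl)oxy]methyl}stannane | CCCC[Sn](CCCC)(CCCC)COCc1ccc(OC)cc1 | intermediate
14 | [(4-methoxybenzyl)oxy]methyllithium (not isolated) | [Li]COCc1ccc(OC)cc1 | intermediate
15 | open-chain ketone, G6-OTBS | O=C(COCc1ccc(OC)cc1)[C@H](OCc1ccc(OC)cc1)[C@H]2OC(C)(C)O[C@H]2[C@H](O[Si](C(C)C)(C(C)C)C(C)C)CO[Si](C)(C)C(C)(C)C | intermediate
16 | open-chain hydroxy ketone, G6-OH | O=C(COCc1ccc(OC)cc1)[C@H](OCc1ccc(OC)cc1)[C@H]2OC(C)(C)O[C@H]2[C@H](O[Si](C(C)C)(C(C)C)C(C)C)CO | intermediate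
17 | open-chain 1,6-keto-aldehyde (key-step precursor) | O=C(COCc1ccc(OC)cc1)[C@H](OCc1ccc(OC)cc1)[C@H]2OC(C)(C)O[C@H]2[C@H](O[Si](C(C)C)(C(C)C)C(C)C)C=O | intermediate
18 | cyclitol cis-1,2-diol (key-step product) | COc1ccc(cc1)COC[C@]2(O)[C@H](OCc3ccc(OC)cc3)[C@H]4OC(C)(C)O[C@H]4[C@H](O[Si](C(C)C)(C(C)C)C(C)C)[C@H]2O | intermediate
19 | benzoyl chloride | O=C(Cl)c1ccccc1 | starting material
20 | 2-O-benzoate of 18 | COc1ccc(cc1)COC[C@]2(O)[C@H](OCc3ccc(OC)cc3)[C@H]4OC(C)(C)O[C@H]4[C@H](O[Si](C(C)C)(C(C)C)C(C)C)[C@H]2OC(=O)c5ccccc5 | intermediate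
21 | 1,4,5-triol (cis-4,5-diol) | COc1ccc(cc1)COC[C@]2(O)[C@H](OCc3ccc(OC)cc3)[C@@H](O)[C@@H](O)[C@H](O[Si](C(C)C)(C(C)C)C(C)C)[C@H]2OC(=O)c4ccccc4 | intermediate
22 | 4,5-cyclic thionocarbonate | COc1ccc(cc1)COC[C@]2(O)[C@H](OCc3ccc(OC)cc3)[C@H]4OC(=S)O[C@H]4[C@H](O[Si](C(C)C)(C(C)C)C(C)C)[C@H]2OC(=O)c5ccccc5 | intermediate
23 | bis-PMB cyclohexene (C4=C5) | COc1ccc(cc1)COC[C@]2(O)[C@H](OCc3ccc(OC)cc3)C=C[C@H](O[Si](C(C)C)(C(C)C)C(C)C)[C@H]2OC(=O)c4ccccc4 | intermediate
24 | 1,6,7-triol | OC[C@]1(O)[C@H](O)C=C[C@H](O[Si](C(C)C)(C(C)C)C(C)C)[C@H]1OC(=O)c2ccccc2 | intermediate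
25 | 2,7-dibenzoate trans-1,6-diol | O=C(OC[C@]1(O)[C@H](O)C=C[C@H](O[Si](C(C)C)(C(C)C)C(C)C)[C@H]1OC(=O)c2ccccc2)c3ccccc3 | intermediate
26 | C1–C6 vinyl epoxide | O=C(OC[C@]12O[C@H]1C=C[C@H](O[Si](C(C)C)(C(C)C)C(C)C)[C@H]2OC(=O)c3ccccc3)c4ccccc4 | intermediate
27 | 3-O-TIPS chlorohydrin | O=C(OC[C@]1(O)[C@H](Cl)C=C[C@H](O[Si](C(C)C)(C(C)C)C(C)C)[C@H]1OC(=O)c2ccccc2)c3ccccc3 | intermediate
28 | CNP0326102.1 | O=C(OC[C@]1(O)[C@H](Cl)C=C[C@H](O)[C@H]1OC(=O)c1ccccc1)c1ccccc1 | target

Total step count: 21. Longest linear sequence: 20 steps (steps 1–7 and 9–21, from 1 to 28); step 8 is a one-step side branch.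

Steps most likely to fail

Step 12. The closure may suffer from poor facial selectivity, because the lower face also carries the ketal oxygens. It may also suffer from reductive loss of an α-alkoxy group before the ring closes. The same C1–C2 bond can then be made as an alkene. Setting out from 17, double Wittig methylenation (Ph3P=CH2 from Ph3PCH3Br and KN(SiMe3)2, THF, −78 to 0 °C) should give the octa-1,7-diene F1. Ring-closing metathesis with the second-generation Grubbs catalyst (CH2Cl2, 40 °C) should then give the C1=C2 cyclohexene F2. Dihydroxylation with OsO4 (cat.) and N-methylmorpholine N-oxide, which approaches anti to both allylic ethers on C3 and C6, comes back to the route at 18.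

Step 17. The benzylic oxocarbenium ion of the C7 ether may be intercepted by the neighbouring tertiary hydroxyl, leading to acetal formation and then over-oxidation. The freed allylic alcohol may also be oxidised. The fallback leaves oxidation altogether. Setting out from 23, acidolysis with CF3CO2H in CH2Cl2 at 0 °C in the presence of 1,3-dimethoxybenzene releases each PMB group as a carbocation at the alcohol oxidation level. The arene traps this cation by Friedel–Crafts alkylation, so no acetal can form. The TIPS ether and benzoate persist, and the sequence comes back at 24. No new compound arises on this path (F0).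

Step 20. Three processes may erode regio- and stereochemical fidelity: competing SN2' attack at C4, participation of the C7 benzoate carbonyl at C6, or partial ionisation. The fallback replaces the proton by silicon. Setting out from 26, Me3SiCl with Bu4NCl (cat.) in CH2Cl2 at −20 °C activates the oxirane oxygen, traps it at once as a silyl ether and delivers chloride to C6 within the ion pair. This should give the 1-O-trimethylsilyl chlorohydrin F3. HF·pyridine as in step 21 then strips both silyl groups and comes back to the route at 28.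

Further compounds
F1 | step 12 | octa-1,7-diene (both carbonyl groups of 17 replaced by C=CH2) | C=C(COCc1ccc(OC)cc1)[C@H](OCc1ccc(OC)cc1)[C@H]2OC(C)(C)O[C@H]2[C@H](O[Si](C(C)C)(C(C)C)C(C)C)C=C
F2 | step 12 | C1=C2 cyclohexene (3-OTIPS upper; 4,5-O-isopropylidene lower; 6-OPMB upper; C7H2OPMB on C1) | COc1ccc(cc1)COCC2=C[C@@H](O[Si](C(C)C)(C(C)C)C(C)C)[C@@H]3OC(C)(C)O[C@@H]3[C@H]2OCc4ccc(OC)cc4
F0 | step 17 | none | none
F3 | step 20 | 1-O-trimethylsilyl-3-O-TIPS chlorohydrin | O=C(OC[C@]1(O[Si](C)(C)C)[C@H](Cl)C=C[C@H](O[Si](C(C)C)(C(C)C)C(C)C)[C@H]1OC(=O)c2ccccc2)c3ccccc3
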